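A leftover starts this: at the last reading of the north run, 60.0 min, Q stands at 83.0% and E at 13.8%, so 3.2 percentage points of the charge is in neither.

| setting | south | north | north-east | delta | alpha | zeta |
|---|---|---|---|---|---|---|
| Q | 3 M | 3 M | 1.5 M | 3.0 M | 3.0 M | 3.0 M |
| G | 1.5 mM | 2.2 mM | 3 mM | 3.0 mM | 3.0 mM | 3.0 mM |
| temperature | −40 °C | −5 °C | −40 °C | −5 °C | 25 °C | −35 °C |
| remark | run made earlier | run made earlier | run made earlier |  |  |  |
| time |  |  |  | 80 min | 80 min | 80 min |

- south (time / min: E / %, Q / %): 25.0: 0, 100.7; 60.0: 0, 99.6; 150: 0.6, 100.4; 240: 0.9, 97.5; 300: 0, 99.3; 360: 1.5, 98.9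
- north (time / min: E / %, Q / %): 5.00: 2.5, 99.3; 8.00: 3.4, 96.9; 15.0: 3.9, 95.1; 25.0: 7.0, 92.1; 40.0: 11.6, 88.8; 60.0: 13.8, 83.0
- north-east (time / min: E / %, Q / %): 30.0: 0, 99.6; 80.0: 0.4, 100.0; 180: 2.7, 98.3; 300: 3.0, 97.0; 360: 2.0, 98.3

(standard deviation of a reading: 1 percentage point)

* the best flask by amount of E, in percent of the Q charged; "all alike" if 1.5 percentage points covers them all (delta / alpha / zeta / all alike)
* amount of E at the end, in percent of the Q charged, delta
* amount of E at the end, in percent of the Q charged, alpha
* amount of E at the end, in percent of the Q charged, zeta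

Two views of these runs stand against each other. The forecast sees one step, Q to E, sped up by G and by warmth, and it mentions the gap as a doubt: “North's Q balance may be slipping slightly”. Its numbers are 25% for delta, 90% for alpha and 1.1% for zeta, with alpha best.

My view starts from the same step and computes a correction to it. Each reading scatters by 1 point, so the gap is a hint, but I take it as real. Suppose E, made at a steady pace, leaks onward to something unread, with a lifetime τ (a consecutive reaction, E being the intermediate). Early on, what has leaked divided by the E present is t/(2τ), where t is the time. The north run then gives τ = 129 min at 2.2 mM of G. If the leak goes with G, as the forecast takes the making to do, the leak lifetime τ of E at −5 °C and 3.0 mM of G is 94.9 min.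

In delta, Q falling at the north pace, scaled to its G, turns over 28.7% in 80 min. The leak ratio is 0.422, so E comes to 20.2%, against the forecast's 25%.

No reading shows how the leak warms. With no warming of the leak, and with E made at the forecast's rate constant of about 0.0500 min⁻¹, alpha holds 52.2% as E at 80 min, below the forecast's 90%. The forecast reads the making as about 50-fold faster between its cold and warm runs, and a leak that warms at all pulls alpha lower still. So I bet on delta. On zeta I have no quarrel with 1.1%.

    E + G ⇌ J + G, rate k1*[G]*[E] forward; the back reaction follows from the equilibrium constant (K = 7.90, k = 0.259 L mol⁻¹ s⁻¹, Ea = 37.0 kJ mol⁻¹, ΔH = −23.0 kJ mol⁻¹)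
    Q + G ⇌ E + G, rate k2*[Q]*[G] forward; the back reaction follows from the equilibrium constant (K = 1.10, k = 0.488 L mol⁻¹ s⁻¹, Ea = 63.0 kJ mol⁻¹, ΔH = 13.0 kJ mol⁻¹)
    (constants at 25 °C)

The flasks give 18.3% in delta, 15.2% in alpha and 1.09% in zeta, so delta is best. The unread product is J, and alpha holds 69.1% of it at 80.0 min, beside 15.2% of E. The one-step view holds in zeta, where J at 0.0483% is far less than E at 1.09%. In delta, J over E is 0.455, against the 0.422 from τ. In a flask like delta but with 0.750 mM of G, τ stretches to 380 min, which gives a ratio of 0.105, and the flask shows 0.0941.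

(The data are simulated for substances that don't exist.)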